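**Plan**
- Retrosynthesis: ring C is opened first by cutting C3–C4 and O1–C2 together. This gives 2-hydroxy-4-methoxybenzaldehyde and a terminal aryl alkyne whose atoms add up exactly to the target. The alkyne is then cut back to an aldehyde, and the furan is cut at its O–C2 and C3–C3a bonds to an o-iodophenol and 4-ethynylanisole.
- Forward order: furan ring (Sonogashira/5-endo-dig), then CHO → C≡CH homologation, then ring C last in a hydroacylation/oxa-Michael relay.
- Enabling feature: on ring A the phenolic O1 (on C8a) sits ortho to the carbonyl carbon C4 (on C4a), so the same oxygen first chelates Rh at the formyl C–H and then attacks C2. C5 carries no OH, so the chalcone does not close unaided and the flavanone does not reopen.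
- Oxidation level: the C2–C3 unit enters as an alkyne, not an alkene, so the key step is redox-neutral and needs no oxidant or helper group.
- Stereochemistry: C2 (S) is the only stereocentre. A chalcone isomerase sets it in the last step, and nothing follows that could scramble it.

Key step: step 3

Assumption: a recombinant type II (legume-type, 6'-deoxychalcone-accepting) chalcone isomerase is counted as an obtainable catalyst, not as a starting material.

**Step 1**
Reactants: 1 4-hydroxy-3-iodobenzaldehyde; 2 1-ethynyl-4-methoxybenzene
Product: 4 2-(4-methoxyphenyl)-1-benzofuran-5-carbaldehyde, via alkynylphenol 3 (not isolated)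
Conditions: PdCl2(PPh3)2 (cat.), CuI (cat.), Et3N, DMF, 70 °C
Reagents that add atoms: none
Why: Sonogashira coupling at the C–I bond gives 3, whose phenol (acidified by the para formyl group) adds 5-endo-dig to the metal-activated alkyne at the anisyl-bearing carbon, a tandem Sonogashira/heteroannulation that is standard for 2-arylbenzofuran-5-carbaldehydes and forms no stereocentre.

**Step 2**
Reactants: 4 2-(4-methoxyphenyl)-1-benzofuran-5-carbaldehyde
Product: 5 5-ethynyl-2-(4-methoxyphenyl)-1-benzofuran
Conditions: Ohira–Bestmann reagent, K2CO3, MeOH/THF, rt
Reagents that add atoms: dimethyl (1-diazo-2-oxopropyl)phosphonate, CC(=O)C(=[N+]=[N-])P(=O)(OC)OC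
Why: In this Seyferth–Gilbert homologation (Ohira–Bestmann form), methanolysis frees the diazomethylphosphonate anion, which olefinates the non-enolisable aldehyde, and loss of N2 with a 1,2-H shift gives the terminal alkyne under conditions that leave the benzofuran and aryl ethers untouched.

**Step 3**
Reactants: 5 5-ethynyl-2-(4-methoxyphenyl)-1-benzofuran; 6 2-hydroxy-4-methoxybenzaldehyde
Product: 8 (2S)-7-methoxy-2-[2-(4-methoxyphenyl)-1-benzofuran-5-yl]-2,3-dihydro-4H-chromen-4-one, via chalcone 7 (not isolated)
Conditions: [RhCl(cod)]2 (2.5 mol %), dppf (5 mol %), Na2CO3 (10 mol %), PhMe, 80 °C, slow addition of 5; then thiol-silica filtration and solvent swap to DMSO, type II chalcone isomerase (EC 5.5.1.6), KPi buffer pH 7.5, HP-β-cyclodextrin, 30 °C, dark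
Reagents that add atoms: none
Why: Proposed new method: the phenoxide of 6 binds Rh(I) and steers it into the formyl C–H bond to give a five-membered O,C-chelated acyl rhodium(III) hydride that resists decarbonylation, syn insertion of the terminal alkyne of 5 into Rh–H places Rh on the terminal carbon, C–C reductive elimination makes C3–C4 and releases (E)-chalcone 7, and the isomerase then holds 7 with its 2'-phenoxide over C2 of the enone, stabilises the enolate through its hydrogen-bond network and makes O1–C2 before C3 is protonated. The closest known reaction types are the rhodium-catalysed hydroacylation of alkynes with salicylaldehydes followed in the same flask by oxa-Michael closure to chroman-4-ones, and the chalcone isomerase cyclisation of 6'-deoxy-2'-hydroxychalcones to (2S)-flavanones, so only the telescoping of the two catalysts and the long benzofuran B ring plus the 4'-O-methyl group on the enzyme substrate are new. Ring C closes in the 6-endo-trig mode. C2 is the only new stereocentre and is set by the enzyme pocket, which exposes a single face of the C2=C3 bond to the phenoxide and gives the 2S series with every substrate this class is known to turn over, something no small-molecule catalyst does reliably for a chalcone without an extra activating group at C3. The step needs linear over branched hydroacylation, which the unsubstituted alkyne terminus and the bulky dppf-bound rhodacycle should secure, and enzymatic over spontaneous closure, which the missing 6'-OH secures because the single 2'-OH is locked in a hydrogen bond to C4=O and closes only slowly at pH 7.5 without the enzyme. Acceptance of 7 is argued from the bond-making contacts of the enzyme, which all lie around O1, C4=O and C2, while the far end of ring B is expected to point to the open mouth of the cleft where the added aryl-furan can be accommodated.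

**Compound list**
1 | 4-hydroxy-3-iodobenzaldehyde | O=Cc1ccc(O)c(I)c1 | starting material
2 | 1-ethynyl-4-methoxybenzene | C#Cc1ccc(OC)cc1 | starting material
3 | 4-hydroxy-3-[(4-methoxyphenyl)ethynyl]benzaldehyde | O=Cc1ccc(O)c(C#Cc2ccc(OC)cc2)c1 | intermediate
4 | 2-(4-methoxyphenyl)-1-benzofuran-5-carbaldehyde | COc1ccc(-c2cc3cc(C=O)ccc3o2)cc1 | intermediate
5 | 5-ethynyl-2-(4-methoxyphenyl)-1-benzofuran | COc1ccc(-c2cc3cc(C#C)ccc3o2)cc1 | intermediate
6 | 2-hydroxy-4-methoxybenzaldehyde | COc1ccc(C=O)c(O)c1 | starting material
7 | (E)-1-(2-hydroxy-4-methoxyphenyl)-3-[2-(4-methoxyphenyl)-1-benzofuran-5-yl]prop-2-en-1-one | COc1ccc(-c2cc3cc(/C=C/C(=O)c4ccc(OC)cc4O)ccc3o2)cc1 | intermediate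
8 | (2S)-7-methoxy-2-[2-(4-methoxyphenyl)-1-benzofuran-5-yl]-2,3-dihydro-4H-chromen-4-one | COc1ccc(-c2cc3cc([C@@H]4CC(=O)c5ccc(OC)cc5O4)ccc3o2)cc1 | target

Total step count: 3. Longest linear sequence: 3 steps (1 → 4 → 5 → 8).

**Steps most likely to fail**

Step 3. Several processes could go wrong:
- The aryl alkyne may oligomerise on Rh(I), or insertion may go the branched way.
- The base of the first stage may start a racemic ring closure.
- The enzyme may bind the long, poorly soluble, 4'-O-methylated chalcone too weakly to outrun the background reaction.

Step 1. Glaser-type homocoupling of 2 may consume the alkyne, and the 5-endo closure may stall at the alkynylphenol stage. The fallback sets out from 1 and comes back at 4. Heck coupling of 1 with commercial 4-vinylanisole (Pd(OAc)2, P(o-tol)3, Et3N, DMF, 100 °C) gives (E)-4-hydroxy-3-[2-(4-methoxyphenyl)ethenyl]benzaldehyde F1. Oxidative C–O cyclisation of this o-hydroxystilbene with PhI(OAc)2 in MeCN then forms the furan ring of 4.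

Step 2. Olefination of the sparingly soluble aldehyde may be slow, and methanol may trap the vinylidene before the 1,2-shift. The fallback sets out from 4 and comes back at 5. Corey–Fuchs dibromoolefination (CBr4, PPh3, CH2Cl2, 0 °C) gives 5-(2,2-dibromoethenyl)-2-(4-methoxyphenyl)-1-benzofuran F2. Treatment with n-BuLi (THF, −78 °C) induces Fritsch–Buttenberg–Wiechell rearrangement, and an aqueous quench gives 5.

**Further compounds**
F1 | step 1 | (E)-4-hydroxy-3-[2-(4-methoxyphenyl)ethenyl]benzaldehyde | COc1ccc(/C=C/c2cc(C=O)ccc2O)cc1
F2 | step 2 | 5-(2,2-dibromoethenyl)-2-(4-methoxyphenyl)-1-benzofuran | COc1ccc(-c2cc3cc(C=C(Br)Br)ccc3o2)cc1
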